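## The problem

1. The target 21 is a daucane sesquiterpene diester, a trans-fused bicyclo[5.3.0]dec-8-ene. Daucane numbering is used throughout: five-membered ring C1–C5; seven-membered ring C1, C5, C6, C7, C8, C9, C10; C1 is the quaternary ring-fusion carbon (methyl C15), C4 the isopropyl carbinol, C5 the ring-fusion CH, C6 the 4-hydroxybenzoyloxy carbon, C8 the olefinic carbon with methyl C14, C10 the isovaleryloxy carbon. β is the face that carries C15, and the SMILES corresponds to 1S,4S,5S,6R,10S.
2. Five stereocentres are contiguous (C10–C1–C5, with C4 and C6 both on C5); the quaternary C1 sits in the middle and C4 is a fully substituted carbinol next to the ring fusion.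
3. C15, the isopropyl group and both acyloxy groups are on the β-face, while H5 and the C4 hydroxyl are α. Once the trans ring fusion exists, the angular methyl can therefore send an oxidant to the α-face of a C3=C4 bond and hydride to the α-face of carbonyls at C6 and C10; the trans relation of C1 and C5 itself has no such control element.
4. The seven-membered ring is the structural obstacle: it must be formed beside a quaternary carbon, it holds a trisubstituted C8=C9 bond, and its C10 oxygen is allylic and neopentyl.
5. The feature that opens the problem is C9: it is the only carbon of the seven-membered ring without substituent or stereochemistry, it lies between C10 and the methyl-bearing C8, and C10 has the hydrogen-free C1 on its other side.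
6. Without C9 the ring is a cyclohexane with oxygen at C10 and C6 in a 1,4-relation and methyl groups on both carbons next to C10, the pattern of 2,6-dimethyl-1,4-benzoquinone. A C10 ketone in that ring can enolize only toward C8, so one carbon can be put back exactly between C10 and C8 as part of an enone.
7. Sensitive points: the tertiary C4 hydroxyl is β to C6 (an aldol relation, so dehydration, retro-aldol and an epimerizable C5 whenever C6 is a ketone); the C7 methylene lies between C6 and the alkene; the C10 ester is allylic; the two esters differ and one carries a free phenol.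

## Retrosynthesis

**Ester and silyl bonds (21 ⇒ 20 ⇒ 17 + 18; 15 ⇒ 14).** The phenol O–Si bond and the two acyl C–O bonds are cut first. In the forward direction the C10 hydroxyl of 14 is acylated while C6 is still masked, and the C6 hydroxyl of 17 is acylated afterwards with acid 18. The two secondary hydroxyls therefore never have to be told apart and the tertiary C4 hydroxyl needs no protection. Diol 14 has lost the twelve acyl carbons. The forward steps must be acyl transfers that leave a tertiary alcohol alone and a desilylation that spares two esters.

**Carbinol C–H bonds at C6 and C10 (17 ⇒ 16 ⇒ 15; 14 ⇒ 13).** Both secondary carbinols are traced to ketones. C6 stays a dimethyl ketal until C10 is dealt with, because a free C6 ketone and a C10 enone would share the acidic C7 methylene. This cut is preferred to carrying carbinols through the synthesis because the angular methyl can set both: the two oxygens are cis to C15, which is what hydride addition from the open α-face gives. Enone 13 has three stereocentres instead of five. The forward steps need a 1,2-reduction of 13 and a reduction of ketone 16 that is faster than its enolization.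

**Deletion of C9 (13 ⇒ 12 ⇒ 11 ⇒ 10).** The C9–C10 and C8–C9 bonds are cut and C8 is rejoined to C10. This turns the cycloheptenone 13 into siloxycyclopropane 11 and then into silyl enol ether 10 of a trans-hydrindanone. The neighbouring cuts (C8=C9 by metathesis, C9–C10 by vinyl-metal addition) leave an open chain to be closed to a seven-membered ring beside quaternary C1, and leave C10 to be set on a flexible chain. The deletion removes the one carbon that carries no information and leaves a six-membered ring for which an aromatic precursor exists. The gain is not in atom count but in ring class: everything before this point becomes cyclohexane chemistry. The forward reaction must insert one carbon between C10 and C8 only and leave a C8=C9 double bond; the oxidative opening of a siloxycyclopropane through β-chloro ketone 12 does both.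

**C4–O and C3–H bonds (10 ⇒ 9 ⇒ 8 ⇒ 7).** The tertiary alcohol is traced to α-epoxide 8 of cyclopentene 7, and the silyl enol ether of 9 to the enone of 8. Cutting the C4–isopropyl bond instead (isopropyl metal plus C4 ketone) is rejected: the nucleophile would come from the α-face and put oxygen on the β-face, the opposite of what is needed. With the isopropyl group already on C4, the α-face delivers the oxygen. Hydrindenone 7 has two stereocentres and no oxygen on the five-membered ring. The forward steps need an epoxidation that prefers the electron-rich C3=C4 bond to the enone, a 1,4-hydrosilylation, and a hydride that attacks C3.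

**C3=C4 bond (7 ⇒ 6).** The cyclopentene is opened at its double bond. Cutting here, not at C4–C5 or C1–C2, keeps both ring-fusion centres on the six-membered ring, where their trans relation can be set by addition followed by alkylation, and makes the closure a five-ring metathesis. Compound 6 is monocyclic. The forward step must close onto a 1,1-disubstituted alkene that carries the isopropyl group.

**C1–C2 and C4–C5 bonds (6 ⇒ 5 ⇒ 2 + 3 through 4; 2 ⇒ 1).** Removing the allyl group from C1 and the alkenyl group from C5 leads to the achiral cross-conjugated dienone 2 and alkyne 3 (used as its alkenylalane 4); 2 comes from phenol 1 by oxidation. This pair of cuts turns C1, C5, C6, C7, C8, C10, C14 and C15 into one flat, symmetrical building block. The forward direction needs a conjugate addition that distinguishes the two enantiotopic faces of each enone half of 2 (the only absolute stereocontrol of the route, at C5), and an alkylation of the C1 enolate trans to the new substituent, which fixes the trans ring fusion.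

## Roads not taken

Alternative 1: Cut C8=C9 (the most obvious plan). The forward key step is ring-closing metathesis of diene A1, a cyclopentane with a 1-hydroxyallyl arm on C1 and a 1-hydroxy-3-methylbut-3-enyl arm on C5. In A1 all five stereocentres must exist before the ring does. C10 and C6 would come from vinyl- and methallyl-metal additions to aldehydes on freely rotating arms, one of them neopentyl, with no element that controls either; in the chosen plan both are set on the rigid bicycle by the angular methyl. The trans-disubstituted cyclopentane with the C4 carbinol needs its own multistep construction, and the metathesis beside a quaternary carbon comes only after that long run-up.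

Alternative 2: Cut C1–C10. The forward key step is the [3,3]-sigmatropic rearrangement of cis-divinylcyclopropane A2 (cyclopropane C6–C7–C8; one alkene is the C5=C1 bond of a 3-methylcyclopentenone unit, the other an (E)-silyloxyvinyl group C9=C10) to cycloheptadiene A3. This forms the ring, quaternary C1 and C8=C9 at once. The rearrangement passes through a boat in which the trans substituent of the C9=C10 alkene ends trans to C15, so A3 has the wrong configuration at C10. The right one needs the (Z)-enol ether, which places two substituents (C15 and oxygen) inside the boat and slows the reaction below competing hydrogen shifts. C10 would need correction by oxidation and reduction, and C4, C5 and C6 remain open after the key step (C5 only by protonation of an enol). Making A2 is also as long as the whole run-up of the chosen route.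

Alternative 3: Cut C9–C10. The forward key step is the intramolecular Nozaki–Hiyama–Kishi reaction of (Z)-iodoalkene aldehyde A4: chromium reverses the polarity of C9, which adds to the C10 aldehyde, closing the ring and creating C10. The C10 configuration would be decided in a medium-ring transition state with no clear bias, and the aldehyde is neopentyl. A4 needs the same fully substituted cyclopentane as A1 plus a geometrically pure trisubstituted (Z)-vinyl iodide and a protecting group at C6, and the closure consumes chromium in stoichiometric amount at a late stage.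

Key step: step 9

Remark: phenol 1, alkyne 3 and acid 18 are taken as purchasable. C1–C15 and α/β always mean daucane positions and faces as defined above; compounds 2–10 lack C9, and systematic names of the monocyclic and hydrindane compounds use their own locants.

## Route

Step 1
Reactants: 1 4-methoxy-2,6-dimethylphenol
Product: 2 4,4-dimethoxy-2,6-dimethylcyclohexa-2,5-dien-1-one
Conditions: PhI(OAc)2, MeOH, 0 °C → rt
Reagents that add atoms: methanol, CO
Why: Oxidative dearomatization of a para-methoxyphenol with a hypervalent iodine reagent; methanol traps the phenoxenium ion at the methoxy-bearing carbon and gives the quinone monoketal. The product is achiral, with two equivalent enone halves.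

Step 2
Reactants: 2 4,4-dimethoxy-2,6-dimethylcyclohexa-2,5-dien-1-one; 3 3-methylbut-1-yne
Product: 5 (5R)-4,4-dimethoxy-2,6-dimethyl-5-(3-methylbut-1-en-2-yl)cyclohex-2-en-1-one (mixture of C6 epimers), via alkenylalane 4 (not isolated)
Conditions: 3, iBu2AlH, NiCl2(dppp) (3 mol%), THF, 0 → 22 °C; then 2, Cu(OTf)2 (5 mol%), BINOL-derived bis(1-phenylethyl)amine phosphoramidite (10 mol%, enantiomer that gives 5R), THF, −40 °C; pH 7 buffer
Reagents that add atoms: none
Why: Nickel-catalysed α-selective hydroalumination gives the 1,1-disubstituted alkenylalane 4, which adds in a copper-catalysed enantioselective conjugate addition to one of the two equivalent β-carbons of 2; the chiral copper–phosphoramidite complex chooses the face and sets C5, the only catalyst-controlled centre of the route. The methyl-bearing α-carbon (daucane C1) forms as an epimer mixture that converges in step 3; neutral work-up avoids loss of methanol and aromatization.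

Step 3
Reactants: 5 (5R)-4,4-dimethoxy-2,6-dimethyl-5-(3-methylbut-1-en-2-yl)cyclohex-2-en-1-one
Product: 6 (5S,6S)-4,4-dimethoxy-2,6-dimethyl-5-(3-methylbut-1-en-2-yl)-6-(prop-2-en-1-yl)cyclohex-2-en-1-one
Conditions: KN(SiMe3)2, THF, −78 °C; allyl bromide, −78 → 0 °C
Reagents that add atoms: allyl bromide, C=CCBr
Why: Enolate alkylation at the only enolizable carbon (daucane C1; the other α-carbon is olefinic) creates the quaternary centre. The allyl group enters anti to the alkenyl group on the neighbouring carbon (trans alkylation of a 3-substituted 2-methylcyclohexanone enolate), which places C2 and C4 trans and fixes the later trans ring fusion.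

Step 4
Reactants: 6 (5S,6S)-4,4-dimethoxy-2,6-dimethyl-5-(3-methylbut-1-en-2-yl)-6-(prop-2-en-1-yl)cyclohex-2-en-1-one
Product: 7 (3aS,7aS)-4,4-dimethoxy-6,7a-dimethyl-3-(propan-2-yl)-1,3a,4,7a-tetrahydro-7H-inden-7-one
Conditions: second-generation Grubbs catalyst (5 mol%), toluene, 80 °C
Reagents that add atoms: none
Why: Ring-closing metathesis of the allyl group with the 1,1-disubstituted alkene closes the five-membered ring as the trisubstituted cyclopentene C3=C4; the trans, diequatorial arms give the trans-fused hydrindene. The electron-poor trisubstituted enone double bond does not take part.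

Step 5
Reactants: 7 (3aS,7aS)-4,4-dimethoxy-6,7a-dimethyl-3-(propan-2-yl)-1,3a,4,7a-tetrahydro-7H-inden-7-one
Product: 8 epoxy enone: the 2,3-epoxide of 7 with oxygen on the face opposite to the angular methyl (daucane 3α,4α-epoxide)
Conditions: mCPBA, NaHCO3, CH2Cl2, 0 °C
Reagents that add atoms: 3-chloroperoxybenzoic acid, OOC(=O)c1cccc(Cl)c1
Why: Prilezhaev epoxidation; the peracid takes the electron-rich C3=C4 bond and leaves the enone. It approaches the α-face because the angular methyl C15 covers the β-face of the cyclopentene, which puts the C4 oxygen on the α-face.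

Step 6
Reactants: 8 epoxy enone
Product: 9 epoxy silyl enol ether: 2,3-epoxy-4,4-dimethoxy-6,7a-dimethyl-3-(propan-2-yl)-7-(triethylsilyloxy)-2,3,3a,4,5,7a-hexahydro-1H-indene (enol ether C8=C10, epoxide kept)
Conditions: Et3SiH, RhCl(PPh3)3 (1 mol%), benzene, 60 °C
Reagents that add atoms: triethylsilane, CC[SiH](CC)CC
Why: Rhodium-catalysed 1,4-hydrosilylation of the enone with a monohydrosilane delivers hydride to C7 and silicon to oxygen, giving the C8=C10 silyl enol ether directly and in the only possible regiochemistry. Epoxide and ketal are inert.

Step 7
Reactants: 9 epoxy silyl enol ether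
Product: 10 tertiary alcohol: 4,4-dimethoxy-6,7a-dimethyl-3-(propan-2-yl)-7-(triethylsilyloxy)-2,3,3a,4,5,7a-hexahydro-1H-inden-3-ol (daucane 4α-hydroxyl, cis to H5)
Conditions: LiEt3BH, THF, 0 °C → rt; aq. NaHCO3
Reagents that add atoms: none
Why: Hydride opens the trisubstituted epoxide by SN2 attack at the secondary carbon C3, so the tertiary C4–O bond and its α-configuration stay as set in step 5. Silyl enol ether and ketal do not react with the borohydride.

Step 8
Reactants: 10 tertiary alcohol silyl enol ether
Product: 11 siloxycyclopropane: 1-(triethylsilyloxy)-6-methylbicyclo[4.1.0]heptane unit C10–C9–C8 fused to the hydrindane (new CH2 = C9, drawn for α-face addition)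
Conditions: Et2Zn, CH2I2, CH2Cl2, 0 °C → rt; aq. NaHCO3
Reagents that add atoms: diiodomethane, ICI
Why: Simmons–Smith cyclopropanation (Furukawa variant); the zinc carbenoid adds to the electron-rich enol ether, the only C=C bond left in the molecule. The configuration at C8 and C10 has no consequence because both lose it in step 9.

Step 9
Reactants: 11 siloxycyclopropane
Product: 13 (1S,4S,5R)-4-hydroxy-6,6-dimethoxydauc-8-en-10-one, via β-chloro ketone 12 (not isolated)
Conditions: FeCl3 (2.5 equiv), pyridine (1 equiv), DMF, 0 °C; then NaOAc, MeOH, 60 °C
Reagents that add atoms: none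
Why: This is the Ito–Saegusa ring expansion of a 1-siloxybicyclo[4.1.0]heptane: FeCl3 oxidizes the siloxycyclopropane by one electron, chloride takes the silyl group, and the cyclopropyloxy radical breaks the bond shared by the two rings (C8–C10), because this scission gives the tertiary C8 radical and releases the strain of the fused three-membered ring. A second equivalent of FeCl3 transfers chlorine to C8 and gives β-chloro ketone 12, from which acetate removes HCl through the C9 enolate (E1cB). No ring is closed; the six-membered ring is enlarged to the seven-membered ring by turning its C8–C10 bond into the C8–C9–C10 bridge, a one-carbon insertion. No stereocentre is created: C8 becomes sp2, the configuration of C8 and C10 in 11 is erased, and C1, C4 and C5 are untouched. The selectivity needed is regiochemical and the substrate secures it twice: the enol ether could only form toward C8 because C1 is quaternary, so the new carbon lies between C10 and C8, and the elimination can only run toward C9, the one α-carbon with hydrogen, which places the double bond at C8=C9 with C14 on it. The closest precedent is the conversion of siloxycyclopropanes derived from 2-methylcyclohexanone into 3-methylcyclohept-2-enones by FeCl3 in DMF. DMF and pyridine temper the Lewis acidity of the iron salt toward the dimethyl ketal and the tertiary alcohol.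

Step 10
Reactants: 13 (1S,4S,5R)-4-hydroxy-6,6-dimethoxydauc-8-en-10-one
Product: 14 (1S,4S,5R,10S)-6,6-dimethoxydauc-8-ene-4,10-diol (4α,10β)
Conditions: NaBH4, CeCl3·7H2O, MeOH, −78 → −40 °C
Reagents that add atoms: none
Why: Luche reduction, 1,2-selective for the enone. Hydride comes from the α-face, anti to the angular methyl on the neighbouring C1, and gives the 10β-alcohol; the dimethyl ketal is stable in methanol.

Step 11
Reactants: 14 (1S,4S,5R,10S)-6,6-dimethoxydauc-8-ene-4,10-diol
Product: 15 (1S,4S,5R,10S)-4-hydroxy-6,6-dimethoxydauc-8-en-10-yl 3-methylbutanoate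
Conditions: (iPrCH2CO)2O, DMAP, pyridine, CH2Cl2, rt
Reagents that add atoms: 3-methylbutanoic anhydride, CC(C)CC(=O)OC(=O)CC(C)C
Why: DMAP-catalysed acylation of the secondary allylic hydroxyl; the tertiary C4 hydroxyl does not react under these conditions.

Step 12
Reactants: 15 (1S,4S,5R,10S)-4-hydroxy-6,6-dimethoxydauc-8-en-10-yl 3-methylbutanoate
Product: 17 (1S,4S,5S,6R,10S)-4,6-dihydroxydauc-8-en-10-yl 3-methylbutanoate (4α,6β), via ketone 16 (not isolated)
Conditions: PPTS (cat.), acetone/H2O, 0 °C → rt; then NaBH4, CeCl3·7H2O, MeOH, −78 °C
Reagents that add atoms: water, O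
Why: Mild acetal hydrolysis frees the C6 ketone, which is reduced cold and without isolation so that it cannot enolize toward C5 or C7. Hydride adds from the α-face because the β-face of C6 is flanked by C15 and the isopropyl group, giving the 6β-alcohol; the Luche conditions spare the ester.

Step 13
Reactants: 17 (1S,4S,5S,6R,10S)-4,6-dihydroxydauc-8-en-10-yl 3-methylbutanoate; 18 4-[(tert-butyldimethylsilyl)oxy]benzoic acid
Product: 20 (1S,4S,5S,6R,10S)-4-hydroxy-10-(3-methylbutanoyloxy)dauc-8-en-6-yl 4-[(tert-butyldimethylsilyl)oxy]benzoate, via Yamaguchi mixed anhydride 19 (not isolated)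
Conditions: 18, 2,4,6-trichlorobenzoyl chloride, Et3N, THF, rt; then 17, DMAP, toluene, 60 °C
Reagents that add atoms: none
Why: Yamaguchi esterification; the mixed anhydride and DMAP transfer the protected 4-hydroxybenzoyl group to the hindered secondary 6β-hydroxyl with retention. The tertiary hydroxyl stays free and the silyl ether keeps the phenol from acylation.

Step 14
Reactants: 20 (1S,4S,5S,6R,10S)-4-hydroxy-10-(3-methylbutanoyloxy)dauc-8-en-6-yl 4-[(tert-butyldimethylsilyl)oxy]benzoate
Product: 21 (1S,4S,5S,6R,10S)-4-hydroxy-10-(3-methylbutanoyloxy)dauc-8-en-6-yl 4-hydroxybenzoate (target)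
Conditions: Bu4NF, AcOH, THF, 0 °C
Reagents that add atoms: none
Why: Fluoride cleaves the aryl silyl ether; acetic acid buffers the phenoxide so that neither ester is cleaved or migrates.

## Compound list

1 | 4-methoxy-2,6-dimethylphenol | COc1cc(C)c(O)c(C)c1 | starting material
2 | 4,4-dimethoxy-2,6-dimethylcyclohexa-2,5-dien-1-one | COC1(OC)C=C(C)C(=O)C(C)=C1 | intermediate
3 | 3-methylbut-1-yne | CC(C)C#C | starting material
4 | bis(2-methylpropyl)(3-methylbut-1-en-2-yl)aluminium | CC(C)C(=C)[Al](CC(C)C)CC(C)C | intermediate (not isolated)
5 | (5R)-4,4-dimethoxy-2,6-dimethyl-5-(3-methylbut-1-en-2-yl)cyclohex-2-en-1-one, C6 epimers | CC1=CC(OC)(OC)[C@@H](C(=C)C(C)C)C(C)C1=O | intermediate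
6 | (5S,6S)-4,4-dimethoxy-2,6-dimethyl-5-(3-methylbut-1-en-2-yl)-6-(prop-2-en-1-yl)cyclohex-2-en-1-one | CC1=CC(OC)(OC)[C@@H](C(=C)C(C)C)[C@](C)(CC=C)C1=O | intermediate
7 | (3aS,7aS)-4,4-dimethoxy-6,7a-dimethyl-3-(propan-2-yl)-1,3a,4,7a-tetrahydro-7H-inden-7-one | CC1=CC(OC)(OC)[C@H]2C(C(C)C)=CC[C@]2(C)C1=O | intermediate
8 | 2,3-epoxide of 7, oxygen anti to the angular methyl (daucane 3α,4α-epoxide) | CC1=CC(OC)(OC)[C@H]2[C@]3(C(C)C)O[C@@H]3C[C@]2(C)C1=O | intermediate
9 | 2,3-epoxy-4,4-dimethoxy-6,7a-dimethyl-3-(propan-2-yl)-7-(triethylsilyloxy)-2,3,3a,4,5,7a-hexahydro-1H-indene | CC1=C(O[Si](CC)(CC)CC)[C@@]2(C)C[C@H]3O[C@@]3(C(C)C)[C@@H]2C(OC)(OC)C1 | intermediate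
10 | 4,4-dimethoxy-6,7a-dimethyl-3-(propan-2-yl)-7-(triethylsilyloxy)-2,3,3a,4,5,7a-hexahydro-1H-inden-3-ol (daucane 4α-OH) | CC1=C(O[Si](CC)(CC)CC)[C@@]2(C)CC[C@](O)(C(C)C)[C@@H]2C(OC)(OC)C1 | intermediate
11 | siloxycyclopropane of 10 (cyclopropane C8–C9–C10, C9 on the α-face) | C[C@]12C[C@@]1(O[Si](CC)(CC)CC)[C@@]3(C)CC[C@](O)(C(C)C)[C@@H]3C(OC)(OC)C2 | intermediate
12 | 8-chloro-4α-hydroxy-6,6-dimethoxydaucan-10-one (C8 epimers) | CC1(Cl)CC(=O)[C@@]2(C)CC[C@](O)(C(C)C)[C@@H]2C(OC)(OC)C1 | intermediate (not isolated)
13 | (1S,4S,5R)-4-hydroxy-6,6-dimethoxydauc-8-en-10-one | CC1=CC(=O)[C@@]2(C)CC[C@](O)(C(C)C)[C@@H]2C(OC)(OC)C1 | intermediate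
14 | (1S,4S,5R,10S)-6,6-dimethoxydauc-8-ene-4,10-diol | CC1=C[C@H](O)[C@@]2(C)CC[C@](O)(C(C)C)[C@@H]2C(OC)(OC)C1 | intermediate
15 | (1S,4S,5R,10S)-4-hydroxy-6,6-dimethoxydauc-8-en-10-yl 3-methylbutanoate | CC1=C[C@H](OC(=O)CC(C)C)[C@@]2(C)CC[C@](O)(C(C)C)[C@@H]2C(OC)(OC)C1 | intermediate
16 | (1S,4S,5R,10S)-4-hydroxy-6-oxodauc-8-en-10-yl 3-methylbutanoate | CC1=C[C@H](OC(=O)CC(C)C)[C@@]2(C)CC[C@](O)(C(C)C)[C@@H]2C(=O)C1 | intermediate (not isolated)
17 | (1S,4S,5S,6R,10S)-4,6-dihydroxydauc-8-en-10-yl 3-methylbutanoate | CC1=C[C@H](OC(=O)CC(C)C)[C@@]2(C)CC[C@](O)(C(C)C)[C@@H]2[C@H](O)C1 | intermediate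
18 | 4-[(tert-butyldimethylsilyl)oxy]benzoic acid | CC(C)(C)[Si](C)(C)Oc1ccc(cc1)C(=O)O | starting material
19 | 4-[(tert-butyldimethylsilyl)oxy]benzoic 2,4,6-trichlorobenzoic anhydride | CC(C)(C)[Si](C)(C)Oc1ccc(cc1)C(=O)OC(=O)c1c(Cl)cc(Cl)cc1Cl | intermediate (not isolated)
20 | (1S,4S,5S,6R,10S)-4-hydroxy-10-(3-methylbutanoyloxy)dauc-8-en-6-yl 4-[(tert-butyldimethylsilyl)oxy]benzoate | CC1=C[C@H](OC(=O)CC(C)C)[C@@]2(C)CC[C@](O)(C(C)C)[C@@H]2[C@H](OC(=O)c2ccc(O[Si](C)(C)C(C)(C)C)cc2)C1 | intermediate
21 | (1S,4S,5S,6R,10S)-4-hydroxy-10-(3-methylbutanoyloxy)dauc-8-en-6-yl 4-hydroxybenzoate | CC1=C[C@H](OC(=O)CC(C)C)[C@@]2(C)CC[C@](O)(C(C)C)[C@@H]2[C@H](OC(=O)c2ccc(O)cc2)C1 | target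

## Step count and least certain steps

Total step count: 14. Longest linear sequence: 14 steps (1 → 21); 3 and 18 enter as purchased fragments.

**Step 9 (key step).** The Lewis-acidic iron salt may ionize the dimethyl ketal at C6 (ketal loss followed by enolization of the freed ketone) or the tertiary C4 alcohol before the cyclopropane is oxidized; less likely, an outer cyclopropane bond opens and the ring is methylated instead of enlarged. Fallback, a diazoalkane homologation of the ketone in place of the radical opening: from 10, Bu4NF/AcOH frees the saturated hydrindanone F1. TMSCHN2 with Me3Al (CH2Cl2, −78 → −20 °C) adds to the C10 carbonyl and the less substituted α-carbon C8 migrates (the quaternary C1 migrates less readily), giving the α-silyl cycloheptanone F2. K2CO3/MeOH removes silicon to give cycloheptanone F3, and IBX (DMSO, 65 °C) dehydrogenates the only enolizable side to return enone 13.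

**Step 2.** Facial discrimination may be insufficient, or conversion low, because the enone is α-methylated and its β-carbon sits next to the fully substituted ketal carbon while the alkenyl nucleophile is branched; on acidic work-up the adduct can also lose methanol and aromatize. Fallback, a racemic addition followed by resolution: from 2, the achiral cuprate made from 2-bromo-3-methylbut-1-ene (t-BuLi, CuBr·SMe2, THF, −78 °C) gives 5 together with its enantiomer F4. Steps 3 and 4 carry the pair on to 6 with its enantiomer F5 and 7 with its enantiomer F6. Compound 7 is separated from F6 by preparative chromatography on a chiral stationary phase, and the route continues from 7.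

**Step 8.** Carbenoid transfer to the tetrasubstituted enol ether, flanked by quaternary C1, may be slow enough for zinc iodide to cleave the silyl enol ether first. Fallback, an enolate in place of the enol ether: from 10, MeLi (THF, 0 °C) cleaves the O–Si bond to the lithium enolate (one regioisomer only). The samarium carbenoid from SmI2 and CH2I2 (THF, −78 °C → rt) converts it into cyclopropanol F7, which FeCl3 opens under the conditions of step 9 to chloro ketone 12 and on to 13.

**Step 12.** The freed C6 ketone may enolize before it is reduced: toward C7 (shift of C8=C9 into conjugation, then loss of the allylic isovalerate by vinylogous elimination) or toward C5 (epimerization to the cis-fused system, or dehydration of the C4 aldol). Fallback, reduction of C6 before the C10 ester exists, followed by site-selective acylation: from 14, the same hydrolysis gives hydroxy ketone F8, which has no leaving group at C10, and the same reduction gives triol F9. One equivalent of 3-methylbutanoic anhydride (DMAP, CH2Cl2, −20 °C) should then acylate the 10β-hydroxyl in preference to the 6β-hydroxyl, which lies between C15 and the isopropyl group, and return 17.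

**Step 13.** Acyl transfer to the 6β-hydroxyl may be slow because C15 and the isopropyl group shield it on the same face, so the mixed anhydride decomposes or reacts at its other carbonyl. Fallback, acylation of the metal alkoxide by a small acyl fluoride instead of nucleophilic catalysis on the neutral alcohol: acid 18 is converted with cyanuric fluoride and pyridine into acid fluoride F10. From 17, LiN(SiMe3)2 (2 equiv, THF, −78 °C) gives the dialkoxide, whose secondary C6 alkoxide reacts with F10 to give 20.

## Further compounds

F1 | step 9 | 4α-hydroxy-6,6-dimethoxy-9-nordaucan-10-one (saturated hydrindanone, C8 epimers) | CC1C(=O)[C@@]2(C)CC[C@](O)(C(C)C)[C@@H]2C(OC)(OC)C1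
F2 | step 9 | 4α-hydroxy-6,6-dimethoxy-9-(trimethylsilyl)daucan-10-one | CC1C([Si](C)(C)C)C(=O)[C@@]2(C)CC[C@](O)(C(C)C)[C@@H]2C(OC)(OC)C1
F3 | step 9 | 4α-hydroxy-6,6-dimethoxydaucan-10-one | CC1CC(=O)[C@@]2(C)CC[C@](O)(C(C)C)[C@@H]2C(OC)(OC)C1
F4 | step 2 | (5S)-4,4-dimethoxy-2,6-dimethyl-5-(3-methylbut-1-en-2-yl)cyclohex-2-en-1-one (enantiomer of 5) | CC1=CC(OC)(OC)[C@H](C(=C)C(C)C)C(C)C1=O
F5 | step 2 | (5R,6R)-4,4-dimethoxy-2,6-dimethyl-5-(3-methylbut-1-en-2-yl)-6-(prop-2-en-1-yl)cyclohex-2-en-1-one (enantiomer of 6) | CC1=CC(OC)(OC)[C@H](C(=C)C(C)C)[C@@](C)(CC=C)C1=O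
F6 | step 2 | (3aR,7aR)-4,4-dimethoxy-6,7a-dimethyl-3-(propan-2-yl)-1,3a,4,7a-tetrahydro-7H-inden-7-one (enantiomer of 7) | CC1=CC(OC)(OC)[C@@H]2C(C(C)C)=CC[C@@]2(C)C1=O
F7 | step 8 | cyclopropanol corresponding to 11 (free C10 hydroxyl) | C[C@]12C[C@@]1(O)[C@@]3(C)CC[C@](O)(C(C)C)[C@@H]3C(OC)(OC)C2
F8 | step 12 | 4α,10β-dihydroxydauc-8-en-6-one | CC1=C[C@H](O)[C@@]2(C)CC[C@](O)(C(C)C)[C@@H]2C(=O)C1
F9 | step 12 | dauc-8-ene-4α,6β,10β-triol | CC1=C[C@H](O)[C@@]2(C)CC[C@](O)(C(C)C)[C@@H]2[C@H](O)C1
F10 | step 13 | 4-[(tert-butyldimethylsilyl)oxy]benzoyl fluoride | CC(C)(C)[Si](C)(C)Oc1ccc(cc1)C(F)=O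
A1 | alternative 1 | 8,9-seco diene triol with the five stereocentres of 21 | C=C[C@H](O)[C@@]1(C)CC[C@](O)(C(C)C)[C@@H]1[C@H](O)CC(C)=C
A2 | alternative 2 | 3-methyl-2-{cis-2-methyl-2-[(E)-2-(tert-butyldimethylsilyloxy)ethenyl]cyclopropyl}cyclopent-2-en-1-one | O=C1CCC(C)=C1[C@@H]1C[C@]1(C)/C=C/O[Si](C)(C)C(C)(C)C
A3 | alternative 2 | 10-epi-10-(tert-butyldimethylsilyloxy)dauca-5,8-dien-4-one | CC1=C[C@@H](O[Si](C)(C)C(C)(C)C)[C@@]2(C)CCC(=O)C2=CC1
A4 | alternative 3 | (Z)-9-iodo-9,10-seco aldehyde with 6-silyl ether | O=C[C@@]1(C)CC[C@](O)(C(C)C)[C@@H]1[C@H](O[Si](C)(C)C(C)(C)C)C/C(C)=C\I
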